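## Analysis of the target

The target is a 4-aryl-3,4-dihydro-2H-chromen-2-one. Ring B is the six-membered aryl lactone (O1, C2, C3, C4, C4a, C8a). It is fused to ring A, a 1,2,4,5-tetrasubstituted resorcinol-type benzene that carries the free hydroxyl O7 at C7 and, at C6, a saturated two-carbon bridge to ring D (3,4-dimethoxyphenyl). C4 carries ring C, a free catechol (3′,4′-dihydroxyphenyl).

The only stereocenter is C4, of R configuration (CIP order C4a > C1′ > C3 > H). It is a doubly benzylic methine β to the lactone carbonyl, with no neighbouring stereocenter or directing group. Its two aryl substituents are both para-oxygenated and of similar size, so an external chiral agent must set it.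

The feature the plan exploits is the placement of oxygen around C4. C4 is bonded to C4a, which is ortho to the O1-bearing carbon C8a and para to the O7-bearing carbon C7. The atoms O1–C8a–C4a–C4 are therefore a latent ortho-quinone methide (an oxa-diene), stabilised by O7 and by O4′ of ring C, in which C4 is trigonal.

Sensitive groups are the aryl ester of ring B (opened by hydroxide, alkoxides, amines and basic alcohols), the catechol (air oxidation, above all under base) and the electron-rich diarylmethine (ionisation or retro-Friedel–Crafts cleavage under strong acid). Three phenols must end free while two stay as methyl ethers, so the protecting groups must come off under neutral, non-nucleophilic conditions. The difficulty is the combination of an unassisted diaryl methine stereocenter, the regiochemistry of ring A (C4a against C8) and an endgame that leaves lactone and catechol intact.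

## Retrosynthetic reasoning

**15 to 14.** Only the three O–benzyl bonds at O7, O3′ and O4′ are cut. Benzyl is chosen because its removal is neutral and reductive, which the aryl lactone, the methyl ethers and the C4–H centre tolerate. The forward reaction must free three phenols and nothing else.

**14 to 11 and 10 (key disconnection).** Ring B is cut at C3–C4 and at O1–C2. This cut is chosen because of the oxygen pattern named above: removing C2 and C3 leaves ortho-quinone methide 11, in which C4 is planar. The two-carbon unit C2–C3 is supplied by the cyclic malonate 10, an acetate enolate equivalent that is acidic enough for a bifunctional amine catalyst. What is gained: ring B and the C4 stereocenter arise in one operation, and because 11 is flat, any precursor of 11 may be racemic. The forward reaction must add the enolate of 10 to one face of C4 of 11 under catalyst control, then close the lactone through O1 and shed the surplus carbons of 10.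

**11 to 9 to 8.** The transient 11 is masked as sulfone 9, cut at the C4–S bond; 9 comes from carbinol 8 by exchange of C4–OH for the sulfonyl group. A sulfinate is chosen as leaving group because mild aqueous base expels it from the phenoxide. This releases 11 slowly and in low concentration, as a catalyst-controlled addition requires. Neither 9 nor 8 needs to be enantioenriched.

**8 to 5 and 7 (from 6).** The C4–C1′ bond is cut, giving salicylaldehyde 5 and aryl Grignard reagent 7, made from aryl bromide 6. Because the configuration at C4 is erased in 11, this bond can be made by the simplest carbonyl addition, with no stereocontrol and with the phenol of 5 left free.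

**5 to 2 and 4 (from 3).** The aryl–alkyl bond C6–CH2 is cut, giving aryl bromide 2 and primary alkylborane 4, the hydroboration product of styrene 3. An sp2–sp3 coupling delivers the saturated bridge directly. No alkene or alkyne then needs to be carried through the cationic chemistry of ring A or reduced in the presence of benzyl ethers.

**2 to 1.** The O7–benzyl bond is cut. In 1 the hydroxyl ortho to the formyl group is tied up in a hydrogen bond, so the other hydroxyl, the future O7, is the one that is alkylated. The oxygen that must later act as O1 of the quinone methide therefore stays free without a protecting-group step.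

## Alternatives that were turned down

**Alternative 1:** the textbook disconnection, at the C4–C1′ bond with ring B already in place. Aldehyde 5 would be converted into coumarin A1 by Wittig olefination and lactonisation. A rhodium–chiral bisphosphine catalysed 1,4-addition (Hayashi–Miyaura reaction) of arylboronic acid A2 would then give 14.
- The step count is about the same as in the chosen route.
- It was turned down on mechanism. In A1 the oxygen O7 is conjugated through C4a with the enoate, so C4 is a deactivated, push–pull acceptor, and insertion into the aryl–rhodium bond is slow.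
- The electron-rich A2 protodeboronates in the aqueous medium while it waits, so a large excess of a costly partner would be needed.
- The hot aqueous conditions also threaten the aryl lactone.
- The step makes one bond only and leaves the ring construction to a separate operation.
- It is kept as the fallback for the key step.

**Alternative 2:** disconnection at C4–C4a and O1–C2, the biomimetic union of the bibenzyl resorcinol A3 with a cinnamoyl unit. In its asymmetric form this is an N-heterocyclic carbene catalysed oxidative (3+3) annulation of A3 with enal A4 through an α,β-unsaturated acyl azolium, giving lactone A5.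
- It is the shortest route on paper.
- A3 offers two nucleophilic carbons (the future C4a and the future C8, between the two oxygens) and two hydroxyls. O-acylation by the acyl azolium and attack at the wrong carbon compete with the wanted pathway.
- The stoichiometric quinone oxidant and the base meet a free, easily oxidised resorcinol.
- The protic acid variant of the same bond formation is racemic and reversible.
- Enantiocontrol in this reaction class rests on naphthols and symmetric phenols, where these regiochemical questions do not arise.

**Alternative 3:** disconnection at the C4–H bond. Carbinol 8 would be oxidised to benzophenone A6 and converted by Wittig olefination and lactonisation into the 4-arylcoumarin A7. A7 would be reduced enantioselectively with a chiral copper hydride catalyst or by asymmetric hydrogenation.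
- A7 is a doubly deactivated acceptor: both aryl groups on C4 push electrons into the enoate.
- A copper hydride and silane system is prone to reduce the aryl ester further, to lactol A8, which would have to be reoxidised to 14.
- From 8 this costs three to four steps against two in the chosen route, and ring and stereocenter are made in separate operations.

Key step: step 5

Assumption: catalyst Q is 3-{[3,5-bis(trifluoromethyl)phenyl]amino}-4-{[(9R)-6′-methoxycinchonan-9-yl]amino}cyclobut-3-ene-1,2-dione, the squaramide of 9-amino-9-deoxy-epi-quinidine. It is assumed to deliver the 4R adduct; if its sense of induction on 11 proves to be 4S, the pseudoenantiomeric (8α,9S) squaramide from 9-amino-9-deoxy-epi-quinine is used with no other change.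

## Route

Step 1
Reactants: 1 5-bromo-2,4-dihydroxybenzaldehyde
Product: 2 4-(benzyloxy)-5-bromo-2-hydroxybenzaldehyde
Conditions: BnBr (1.05 equiv), NaHCO3, KI (cat.), MeCN, 70 °C
Reagents that add atoms: benzyl bromide, BrCc1ccccc1
Why: Williamson etherification under a weak base; the 4-hydroxyl (para to the formyl group, ortho to bromine) is the more acidic one, while the 2-hydroxyl is held in a hydrogen bond to the aldehyde, so mono-benzylation at the future O7 is expected.

Step 2
Reactants: 2 4-(benzyloxy)-5-bromo-2-hydroxybenzaldehyde; 3 4-ethenyl-1,2-dimethoxybenzene (3,4-dimethoxystyrene)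
Product: 5 4-(benzyloxy)-5-[2-(3,4-dimethoxyphenyl)ethyl]-2-hydroxybenzaldehyde, via alkylborane 4 (not isolated)
Conditions: 3 (1.5 equiv), 9-BBN (1.4 equiv), THF, 0 °C to rt; then 2, Pd(OAc)2 (3 mol%), SPhos (6 mol%), aq. K3PO4, THF, 65 °C
Reagents that add atoms: none
Why: Anti-Markovnikov hydroboration of 3 gives primary alkylborane 4, which couples with aryl bromide 2 in a B-alkyl Suzuki–Miyaura reaction; the electron-rich dialkylbiarylphosphine SPhos should make oxidative addition into the electron-rich C–Br bond and reductive elimination faster than β-hydride elimination. The styrene is kept in slight excess over the borane so that no B–H is left to reduce the aldehyde.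

Step 3
Reactants: 5 4-(benzyloxy)-5-[2-(3,4-dimethoxyphenyl)ethyl]-2-hydroxybenzaldehyde; 6 1,2-bis(benzyloxy)-4-bromobenzene
Product: 8 rac-5-(benzyloxy)-2-{[3,4-bis(benzyloxy)phenyl](hydroxy)methyl}-4-[2-(3,4-dimethoxyphenyl)ethyl]phenol, via Grignard reagent 7 (not isolated)
Conditions: 6 (2.5 equiv), Mg, THF, 40 °C; then 5, THF, 0 °C; aq. NH4Cl, 0 °C
Reagents that add atoms: none
Why: Grignard addition to the aldehyde; the first equivalent of 7 is consumed by the phenol and the resulting magnesium phenoxide chelates the formyl group, which the second equivalent attacks. The carbinol centre is made as a racemate on purpose, because it is erased in step 5.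

Step 4
Reactants: 8 rac-5-(benzyloxy)-2-{[3,4-bis(benzyloxy)phenyl](hydroxy)methyl}-4-[2-(3,4-dimethoxyphenyl)ethyl]phenol
Product: 9 rac-5-(benzyloxy)-2-{[3,4-bis(benzyloxy)phenyl](4-methylbenzenesulfonyl)methyl}-4-[2-(3,4-dimethoxyphenyl)ethyl]phenol
Conditions: p-TolSO2H (1.5 equiv), CH2Cl2, 0 °C to rt
Reagents that add atoms: 4-methylbenzenesulfinic acid, Cc1ccc(S(=O)O)cc1
Why: Acid-promoted SN1 substitution; the carbinol ionises easily to a benzhydryl cation stabilised by the para-benzyloxy groups of rings A and C, and the sulfinic acid captures it at sulfur to give a sulfone that can be stored and triggered by base.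

Step 5
Reactants: 9 rac-5-(benzyloxy)-2-{[3,4-bis(benzyloxy)phenyl](4-methylbenzenesulfonyl)methyl}-4-[2-(3,4-dimethoxyphenyl)ethyl]phenol; 10 2,2-dimethyl-1,3-dioxane-4,6-dione (Meldrum's acid)
Product: 14 (4R)-7-(benzyloxy)-4-[3,4-bis(benzyloxy)phenyl]-6-[2-(3,4-dimethoxyphenyl)ethyl]-3,4-dihydro-2H-chromen-2-one, via ortho-quinone methide 11 (not isolated), via Meldrum's acid adduct 12 (not isolated), via lactone acid 13 (not isolated)
Conditions: 10 (1.2 equiv), Q (5 mol%), 5% aq. NaHCO3, toluene, rt; then 1 M HCl wash, toluene, 90 °C
Reagents that add atoms: none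
Why: NaHCO3 deprotonates the phenol of 9 and the phenoxide expels sulfinate by 1,4-elimination to give ortho-quinone methide 11, in which C4 is trigonal, so both enantiomers of 9 converge on one planar intermediate. The quinuclidine nitrogen of Q deprotonates 10 while the squaramide N–H bonds hold the dienone oxygen of 11 in a defined ion-paired assembly, and the enolate adds to the exocyclic methide carbon from one face, driven by the return of aromaticity to ring A, to give 12. The phenol released by this addition attacks a ring carbonyl of the Meldrum's acid unit (6-exo-trig acyl substitution, closing ring B through O1–C2) with loss of acetone to give acid 13, which decarboxylates on heating through the cyclic transition state of a β-carbonyl acid to give 14. Overall this is a formal (4+2) annulation of the oxa-diene O1=C8a–C4a=C4 with a ketene equivalent; the closest known reaction type is the cinchona squaramide-catalysed addition of Meldrum's acid to ortho-quinone methides released from 2-(1-sulfonylalkyl)phenols under aqueous bicarbonate, which gives 4-substituted 3,4-dihydrocoumarins. The only new stereocenter, C4, is under catalyst control and no substrate element competes. The step needs enantioface selection (secured by the catalyst and by the slow biphasic release of 11, which keeps the uncatalysed addition down), site selection (only C4 of 11 is electrophilic, and the benzyl ethers on O7, O3′ and O4′ block para-quinone methide formation and O-alkylation) and a lactonisation faster than the reverse addition, so that the configuration is locked.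

Step 6
Reactants: 14 (4R)-7-(benzyloxy)-4-[3,4-bis(benzyloxy)phenyl]-6-[2-(3,4-dimethoxyphenyl)ethyl]-3,4-dihydro-2H-chromen-2-one
Product: 15 (4R)-4-(3,4-dihydroxyphenyl)-6-[2-(3,4-dimethoxyphenyl)ethyl]-7-hydroxy-3,4-dihydro-2H-chromen-2-one
Conditions: H2 (1 atm), 10% Pd/C, EtOAc–THF, rt
Reagents that add atoms: none
Why: Heterogeneous hydrogenolysis cleaves the three aryl benzyl ethers under neutral conditions; the methyl ethers, the aryl lactone (no nucleophilic solvent) and the C4–H stereocenter, which bears no heteroatom and is not acidic, should be untouched.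

## Compound list

1 | 5-bromo-2,4-dihydroxybenzaldehyde | O=Cc1cc(Br)c(O)cc1O | starting material
2 | 4-(benzyloxy)-5-bromo-2-hydroxybenzaldehyde | O=Cc1cc(Br)c(OCc2ccccc2)cc1O | intermediate
3 | 4-ethenyl-1,2-dimethoxybenzene | C=Cc1ccc(OC)c(OC)c1 | starting material
4 | 9-[2-(3,4-dimethoxyphenyl)ethyl]-9-borabicyclo[3.3.1]nonane | COc1ccc(CCB2C3CCCC2CCC3)cc1OC | intermediate
5 | 4-(benzyloxy)-5-[2-(3,4-dimethoxyphenyl)ethyl]-2-hydroxybenzaldehyde | COc1ccc(CCc2cc(C=O)c(O)cc2OCc2ccccc2)cc1OC | intermediate
6 | 1,2-bis(benzyloxy)-4-bromobenzene | Brc1ccc(OCc2ccccc2)c(OCc2ccccc2)c1 | starting material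
7 | [3,4-bis(benzyloxy)phenyl]magnesium bromide | Br[Mg]c1ccc(OCc2ccccc2)c(OCc2ccccc2)c1 | intermediate
8 | rac-5-(benzyloxy)-2-{[3,4-bis(benzyloxy)phenyl](hydroxy)methyl}-4-[2-(3,4-dimethoxyphenyl)ethyl]phenol | COc1ccc(CCc2cc(C(O)c3ccc(OCc4ccccc4)c(OCc4ccccc4)c3)c(O)cc2OCc2ccccc2)cc1OC | intermediate
9 | rac-5-(benzyloxy)-2-{[3,4-bis(benzyloxy)phenyl](4-methylbenzenesulfonyl)methyl}-4-[2-(3,4-dimethoxyphenyl)ethyl]phenol | COc1ccc(CCc2cc(C(c3ccc(OCc4ccccc4)c(OCc4ccccc4)c3)S(=O)(=O)c3ccc(C)cc3)c(O)cc2OCc2ccccc2)cc1OC | intermediate
10 | 2,2-dimethyl-1,3-dioxane-4,6-dione | CC1(C)OC(=O)CC(=O)O1 | starting material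
11 | 3-(benzyloxy)-6-{[3,4-bis(benzyloxy)phenyl]methylidene}-4-[2-(3,4-dimethoxyphenyl)ethyl]cyclohexa-2,4-dien-1-one | COc1ccc(CCC2=CC(=Cc3ccc(OCc4ccccc4)c(OCc4ccccc4)c3)C(=O)C=C2OCc2ccccc2)cc1OC | intermediate
12 | 5-[(R)-{4-(benzyloxy)-5-[2-(3,4-dimethoxyphenyl)ethyl]-2-hydroxyphenyl}[3,4-bis(benzyloxy)phenyl]methyl]-2,2-dimethyl-1,3-dioxane-4,6-dione | COc1ccc(CCc2cc(c(O)cc2OCc2ccccc2)[C@H](C2C(=O)OC(C)(C)OC2=O)c2ccc(OCc3ccccc3)c(OCc3ccccc3)c2)cc1OC | intermediate
13 | (4R)-7-(benzyloxy)-4-[3,4-bis(benzyloxy)phenyl]-6-[2-(3,4-dimethoxyphenyl)ethyl]-2-oxo-3,4-dihydro-2H-chromene-3-carboxylic acid (mixture at C3) | COc1ccc(CCc2cc3c(cc2OCc2ccccc2)OC(=O)C(C(=O)O)[C@@H]3c2ccc(OCc4ccccc4)c(OCc4ccccc4)c2)cc1OC | intermediate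
14 | (4R)-7-(benzyloxy)-4-[3,4-bis(benzyloxy)phenyl]-6-[2-(3,4-dimethoxyphenyl)ethyl]-3,4-dihydro-2H-chromen-2-one | COc1ccc(CCc2cc3c(cc2OCc2ccccc2)OC(=O)C[C@@H]3c2ccc(OCc4ccccc4)c(OCc4ccccc4)c2)cc1OC | intermediate
15 | (4R)-4-(3,4-dihydroxyphenyl)-6-[2-(3,4-dimethoxyphenyl)ethyl]-7-hydroxy-3,4-dihydro-2H-chromen-2-one | COc1ccc(CCc2cc3c(cc2O)OC(=O)C[C@@H]3c2ccc(O)c(O)c2)cc1OC | target

## Step count and risk

Total step count: 6. Longest linear sequence: 6 steps (1 to 15); compounds 3, 6 and 10 enter as commercial partners.

**Step 5 (key step).** The most likely failure is loss of enantioselectivity. Adduct 12 can fall back to the strongly stabilised 11 by expelling the Meldrum's acid anion before lactonisation locks C4, and an uncatalysed addition can take place at the aqueous interface. The push–pull stabilisation of 11 by O7 and O4′ may also make the addition slow.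

Fallback, using known chemistry: setting out from 5, Wittig olefination with Ph3P=CHCO2Et in hot N,N-diethylaniline with lactonisation in the same flask should give 7-(benzyloxy)-6-[2-(3,4-dimethoxyphenyl)ethyl]-2H-chromen-2-one F1. A 1,4-addition of the commercial arylboronic acid labelled A2 above (excess), catalysed by Rh(acac)(C2H4)2 and (R)-Segphos in dioxane–water at 60 °C, then comes back to the route at 14. The ligand enantiomer is chosen to give 4R.

**Step 4.** The long-lived benzhydryl cation may undergo Friedel–Crafts self-condensation with the electron-rich rings A and D, and the sulfone may lose sulfinate prematurely during purification.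

Fallback: setting out from 8, acetylation of both hydroxyls (Ac2O, pyridine, DMAP cat.) should give rac-[2-(acetyloxy)-4-(benzyloxy)-5-[2-(3,4-dimethoxyphenyl)ethyl]phenyl][3,4-bis(benzyloxy)phenyl]methyl acetate F2. Under the conditions of step 5 with aqueous K2CO3 as the base, cleavage of the aryl acetate and 1,4-elimination of acetate release 11 with no cationic intermediate. The sequence comes back to the route at 14.

**Step 2.** Oxidative addition into the C–Br bond of the phenoxide form of 2 may be slow, so that protodeboronation or β-hydride elimination of 4 takes over. Residual B–H may reduce the formyl group.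

Fallback: setting out from 2 and 3, a Mizoroki–Heck coupling (Pd(OAc)2, P(o-tol)3, Et3N, DMF, 100 °C) should give 4-(benzyloxy)-5-[(E)-2-(3,4-dimethoxyphenyl)ethenyl]-2-hydroxybenzaldehyde F3. Chemoselective hydrogenation of the alkene over Pd/C poisoned with Ph2S (H2, EtOAc, rt), which spares benzyl ethers and the aryl aldehyde, comes back to the route at 5.

**Step 6.** Cleavage of the flanked O7 benzyl ether may be incomplete, the aryl lactone may be opened by adventitious nucleophiles during a long reaction, and the freed catechol may oxidise in air on isolation.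

Fallback: setting out from 14, Lewis acid debenzylation with BCl3 and pentamethylbenzene as cation scavenger (CH2Cl2, −78 °C) cleaves benzyl ethers by a non-reductive mechanism. At this temperature the aryl methyl ethers should remain intact. It comes back to the route at 15 and makes no new intermediate.

## Further compounds

F1 | step 5 | 7-(benzyloxy)-6-[2-(3,4-dimethoxyphenyl)ethyl]-2H-chromen-2-one | COc1ccc(CCc2cc3ccc(=O)oc3cc2OCc2ccccc2)cc1OC
F2 | step 4 | rac-[2-(acetyloxy)-4-(benzyloxy)-5-[2-(3,4-dimethoxyphenyl)ethyl]phenyl][3,4-bis(benzyloxy)phenyl]methyl acetate | COc1ccc(CCc2cc(C(OC(C)=O)c3ccc(OCc4ccccc4)c(OCc4ccccc4)c3)c(OC(C)=O)cc2OCc2ccccc2)cc1OC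
F3 | step 2 | 4-(benzyloxy)-5-[(E)-2-(3,4-dimethoxyphenyl)ethenyl]-2-hydroxybenzaldehyde | COc1ccc(/C=C/c2cc(C=O)c(O)cc2OCc2ccccc2)cc1OC
F0 | step 6 | none | none
A1 | alternative 1 | 7-(benzyloxy)-6-[2-(3,4-dimethoxyphenyl)ethyl]-2H-chromen-2-one | COc1ccc(CCc2cc3ccc(=O)oc3cc2OCc2ccccc2)cc1OC
A2 | alternative 1 | [3,4-bis(benzyloxy)phenyl]boronic acid | OB(O)c1ccc(OCc2ccccc2)c(OCc2ccccc2)c1
A3 | alternative 2 | 4-[2-(3,4-dimethoxyphenyl)ethyl]benzene-1,3-diol | COc1ccc(CCc2ccc(O)cc2O)cc1OC
A4 | alternative 2 | (E)-3-[3,4-bis(benzyloxy)phenyl]prop-2-enal | O=C/C=C/c1ccc(OCc2ccccc2)c(OCc2ccccc2)c1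
A5 | alternative 2 | (4R)-4-[3,4-bis(benzyloxy)phenyl]-6-[2-(3,4-dimethoxyphenyl)ethyl]-7-hydroxy-3,4-dihydro-2H-chromen-2-one | COc1ccc(CCc2cc3c(cc2O)OC(=O)C[C@@H]3c2ccc(OCc4ccccc4)c(OCc4ccccc4)c2)cc1OC
A6 | alternative 3 | {4-(benzyloxy)-5-[2-(3,4-dimethoxyphenyl)ethyl]-2-hydroxyphenyl}[3,4-bis(benzyloxy)phenyl]methanone | COc1ccc(CCc2cc(C(=O)c3ccc(OCc4ccccc4)c(OCc4ccccc4)c3)c(O)cc2OCc2ccccc2)cc1OC
A7 | alternative 3 | 7-(benzyloxy)-4-[3,4-bis(benzyloxy)phenyl]-6-[2-(3,4-dimethoxyphenyl)ethyl]-2H-chromen-2-one | COc1ccc(CCc2cc3c(-c4ccc(OCc5ccccc5)c(OCc5ccccc5)c4)cc(=O)oc3cc2OCc2ccccc2)cc1OC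
A8 | alternative 3 | (4R)-7-(benzyloxy)-4-[3,4-bis(benzyloxy)phenyl]-6-[2-(3,4-dimethoxyphenyl)ethyl]-3,4-dihydro-2H-chromen-2-ol | COc1ccc(CCc2cc3c(cc2OCc2ccccc2)OC(O)C[C@@H]3c2ccc(OCc4ccccc4)c(OCc4ccccc4)c2)cc1OC
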